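- A flat top on the target curve tempts me to call a flask finished, but flat says only that making and losing match, and both may still be large.

in all of them: temperature 100 °C
- winter: substrate 10 mM; the very flask that is asked about, followed so far
- midnight: substrate 6.7 mM; run made earlier
- flask: substrate 10 mM; time 6.0 h

| run | time / h | target / % | substrate / % |
|---|---|---|---|
| winter | 0.417 | 7.8 | 40.8 |
| winter | 0.833 | 18.1 | 35.4 |
| winter | 2.00 | 35.4 | 26.3 |
| winter | 5.00 | 46.1 | 10.8 |
| midnight | 0.833 | 17.2 | 34.3 |
| midnight | 2.00 | 32.7 | 26.4 |
| midnight | 4.00 | 44.6 | 14.5 |
| midnight | 6.00 | 45.7 | 7.3 |

(readings scatter by 1 percentage point)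

- Saturday's: at 6.0 h add substrate, 50.0% of the amount charged, then wait 2.0 h
- Thursday's: change nothing and wait 2.0 h more
- Sunday's: at 6.0 h raise the temperature by 25 K, then wait 2.0 h
- Friday's: at 6.0 h take out 90% of the target then present, then wait 2.0 h

- what is taken out of target is counted as made
- additions bring no volume worth counting
- the earlier runs do not show what temperature does; that part of a forecast is a guess

* target, in percent of the substrate first charged, at 6.0 h
* the remedy with the largest gain of target, or "none" below 2 percentage points (Saturday's / Thursday's / Sunday's / Friday's / none)
* target present, with what was taken out counted in, in percent of the substrate first charged, after Saturday's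
* target present, with what was taken out counted in, in percent of the substrate first charged, after Thursday's

- In percent of the charge, the winter and midnight runs overlapped: substrate read 26.3% and 26.4% at 2.00 h. I therefore treated the steps as first order and took midnight's target reading, 45.7% at 6.00 h, as my value for the winter flask.
- Target read 7.8% and 18.1% at the first two winter readings, and I neglected its loss there. Its climb between the first two readings, divided by mean [substrate], gave 0.650 h⁻¹, the feed constant: feed, the pace of making target as a fraction of the charge, is this constant times [substrate].
- At the end of the midnight run, [substrate] of 7.3% gave a feed of 0.0474 h⁻¹, but target climbed at 0.00550 h⁻¹. Since feed was larger than the climb, target was being lost at 0.0419 h⁻¹.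
- Midnight's substrate was falling at 0.343 h⁻¹, so mean feed over the wait would be 0.724 of its starting value. With loss held fixed, Thursday's gave me −1.5 percentage points, or 44.2%.
- An unseen form stood at 1.26 times substrate at the first winter reading, which I read as a pre-equilibrium. Saturday's dose would split the same way, and with loss held fixed I reckoned 65.0%.
- Friday's, with loss taken as stopped, gave me a gain of 6.9 points, less than my gain for Saturday's. The runs showed nothing of temperature, so I left Sunday's unranked and put Saturday's first of the others.
- The forecast gave 45.5% at the asked time, 56% after Saturday's, 40% after Thursday's and Saturday's as the best remedy, saying of the heat: “Heating is a guess, and probably burns target.”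
- The winter flask gave 45.9% at the asked time, 43.9% after Thursday's and 60.8% after Saturday's, the last less than my 65.0%. Gains were 15 points for Saturday's, 11 points for Friday's and 30 points for Sunday's, so the best remedy was Sunday's.

    substrate ⇌ intermediate (K = 1.30, k = 0.0960 min⁻¹, Ea = 114 kJ mol⁻¹, ΔH = −7.00 kJ mol⁻¹)
    intermediate → target (k = 0.00850 min⁻¹, Ea = 110 kJ mol⁻¹)
    target ⇌ isomer of the product (K = 1.90, k = 0.00360 min⁻¹, Ea = 110 kJ mol⁻¹, ΔH = −90.0 kJ mol⁻¹)
    (constants at 100 °C)

The winter flask had not come to rest at 6.00 h: 0.650 h⁻¹ on [substrate] of 8.47% gives a feed of 0.0551 h⁻¹, and Thursday's still moved target by −2.1 points. In the flask kept at 125 °C, substrate stood at 0% by 6.00 h, so feed there was zero whatever its constant, with target at 76.5% and isomer of the product at 23.5%. Left until 60.0 h, the winter flask held substrate at 0% and intermediate at 0%, while target fell from 45.9% to 34.5% and isomer of the product rose from 35.1% to 65.5%.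

The earlier runs and the new flask are calculated on assumed constants, noise included.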